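If the impurity, charged in each flask below the free catalyst, takes free catalyst one for one, it is the limiting reagent of that side reaction, and what keeps working is the catalyst charged minus the impurity charged.

| setting | Saturday's | Wednesday's | noon | midnight |
|---|---|---|---|---|
| substrate | 0.050 M | 0.050 M | 0.050 M | 0.050 M |
| free catalyst | 0.10 mM | 0.10 mM | 0.10 mM | 0.10 mM |
| impurity | 57 µM | 63 µM | 33 µM | 82 µM |
| remark | run made earlier | run made earlier |  |  |
| time |  |  | 2.5 h | 2.5 h |

| run | time / min | product / % | catalyst intermediate B / % | catalyst intermediate A / % | substrate / % |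
|---|---|---|---|---|---|
| Saturday's | 6.00 | 0.3 | 0.1 | 0.5 | 98.8 |
| Saturday's | 20.0 | 1.8 | 0 | 0 | 97.7 |
| Saturday's | 40.0 | 4.0 | 0 | 0 | 96.2 |
| Saturday's | 50.0 | 4.9 | 0 | 0.2 | 96.0 |
| Saturday's | 80.0 | 6.6 | 0.2 | 0 | 93.4 |
| Wednesday's | 6.00 | 0.6 | 0 | 0 | 99.2 |
| Wednesday's | 12.0 | 1.4 | 0.1 | 0 | 98.7 |
| Wednesday's | 20.0 | 2.1 | 0 | 0 | 97.7 |
| Wednesday's | 40.0 | 3.4 | 0 | 0.7 | 96.1 |
| Wednesday's | 80.0 | 6.1 | 0 | 0 | 93.6 |

(readings scatter by 0.3 percentage points)

* which of these there is most of at the end, counted by the substrate in it, noon (catalyst intermediate A / substrate / product / catalyst intermediate B)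
* which of these there is most of at the end, counted by the substrate in it, midnight (catalyst intermediate A / substrate / product / catalyst intermediate B)
* how much there is at the end of the one of these that leads, in percent of the substrate charged: noon
* how much there is at the end of the one of these that leads, in percent of the substrate charged: midnight

That leaves a live share of 43.0% in Saturday's run and 37.0% in Wednesday's. I take the rate as proportional to substrate and to live catalyst (pseudo-first-order), so the substrate left is exp(−N). From the last product readings, carried to 2.5 h, a fully live charge gives N = 0.298 on Saturday's run and 0.319 on Wednesday's, so I use 0.308.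

The reach N, that value times the live share, is 0.207 for noon and 0.0555 for midnight. Both lie below ln(2), 0.693, and the intermediates can hold 0.200% of the substrate at most, so I expect substrate to lead. I reckon 81.3% left at noon and 94.6% at midnight.

Is one number enough? Wednesday's value carried to Saturday's live share gives 7.05% product against the 6.6% read, a gap of 0.45 percentage points on a scatter of 0.3 points. But Saturday's readings show less product made between 40.0 min and 80.0 min, 2.6 points, than the 4.0% read at 40.0 min, so the straight line in time is loose.

The forecast names substrate at noon, 83% (77% to 88%), and substrate at midnight, 95% (92.5% to 97%), on the ground that “The impurity seems to kill catalyst one-for-one”. For noon my figure is lower.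

The flasks give substrate at 82.6% for noon and substrate at 93.7% for midnight.

    substrate + free catalyst → catalyst intermediate A (k = 71.3 L mol⁻¹ min⁻¹)
    catalyst intermediate A ⇌ catalyst intermediate B (K = 1.12, k = 3.10 min⁻¹)
    catalyst intermediate B → free catalyst + product (k = 3.74 min⁻¹)
    free catalyst ⇌ dormant form (K = 6.10, k = 0.00194 min⁻¹)
    free catalyst + impurity → spent catalyst (k = 6720 L mol⁻¹ min⁻¹)

Read back, these are reaches of 0.191 against my 0.207 at noon and 0.0651 against my 0.0555 at midnight. For a neighbour of noon charged with 2.5 × 10⁻⁴ M of free catalyst, I take the fully live value times its catalyst minus impurity over 0.10 mM, and I reckon a reach of 0.669, so 51.2% substrate left. That flask holds 13.2% of its catalyst charged as spent catalyst and ends with substrate at 48.7%.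

Readings and results were computed for substances that don't exist; noise was put on by code.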